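The readings are simulated with made-up constants; the scatter is artificial.

If the south run was to end with 1.00 % of its charge left as substrate at 780 h, what would the runs so far have to show?

| flask | substrate | free catalyst | time |
|---|---|---|---|
| west | 0.400 M | 0.0200 M |  |
| north-east | 0.240 M | 0.0200 M |  |
| north | 0.400 M | 0.0100 M |  |
| north-west | 0.800 M | 0.0200 M |  |
| south | 0.400 M | 0.0200 M | 780 h |

| west run: time / h | west run: [substrate] / M | north-east run: time / h | north-east run: [substrate] / M | north run: time / h | north run: [substrate] / M | north-west run: time / h | north-west run: [substrate] / M |
|---|---|---|---|---|---|---|---|
| 9.3 | 0.3686 | 9.3 | 0.2109 | 9.3 | 0.3875 | 9.3 | 0.7647 |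
| 28 | 0.3204 | 28 | 0.1729 | 28 | 0.3607 | 28 | 0.7025 |
| 54 | 0.2739 | 54 | 0.1462 | 54 | 0.3353 | 54 | 0.6321 |
| 86 | 0.2428 | 86 | 0.1290 | 86 | 0.3090 | 86 | 0.5666 |
| 120 | 0.2202 | 120 | 0.1166 | 120 | 0.2830 | 120 | 0.5093 |
| 160 | 0.2002 | 160 | 0.1076 | 160 | 0.2603 | 160 | 0.4597 |
| 210 | 0.1788 | 210 | 0.0951 | 210 | 0.2304 | 210 | 0.4069 |
| 260 | 0.1599 | 260 | 0.0853 | 260 | 0.2070 | 260 | 0.3614 |

(readings scatter by 0.001 M)

- Overall: substrate -> product, with free catalyst as catalyst.
- Constant volume, constant temperature.
- Bound and free are read together.
- An order is taken over about fifteen percent of the charge, up and down.

- apparent order in [free catalyst] of the starting rate, round the charge of the west run (the rate where two percent of its substrate have turned into product)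
- apparent order in [substrate] of the starting rate, round the charge of the west run (the rate where two percent of its substrate have turned into product) (one fixed amount of product, the same in the runs compared)
- the north-east run starts with 0.160 M less of substrate than the west run, and with no product. Compared where both hold the same amount of substrate, once fifteen percent of what the north-east run was charged with has turned into product, is the north-east run faster, slower or alike (within a tenth)?
- substrate in the south run at 780 h, as a share of the substrate charged

1. The south run has the charge of the west run, so I took it to follow the west run up to that run's last reading at 260 h, where 40.0 % of the charge was left as substrate.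

2. I went to logarithms. Between 160 h and 260 h the west run gave a decade time of 1020 h: the hours in which the share of the charge left as substrate falls by a factor of 10, as in any first-order loss.

3. Ending at 1.00 % in the south run would need a decade time of 325 h over the remaining 520 h. The reading from the west run is longer than that by a factor of 3.14.

4. The north run, charged with half the free catalyst of the west run, gave 1000 h over the same hours, close to the west run's value. So the late fall showed no sign of following the catalyst.

5. I therefore carried the decade time forward from 260 h and reckoned 12.4 % for the south run at 780 h.

6. The forecast gave 1.5 and 0.2 for the orders, faster for the north-east run, and 12.5 % for the south run, slightly above my figure. It read the runs as “a first-order, catalyst-independent background path, plus a catalysed path that dies within about 100 h”.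

    free catalyst + substrate ⇌ catalyst-substrate complex, settled at all times (4.250 M⁻¹)
    catalyst-substrate complex + free catalyst → product + 2 free catalyst (30.53 M⁻¹ h⁻¹)
    free catalyst → spent catalyst (0.03136 h⁻¹)
    substrate → product (0.002210 h⁻¹)

The flask gave 12.6 % in the south run, with 1.6, 0.087 and faster as the other answers. The power-law fit, with a root mean square residual of 26 times the scatter, gave 0.908 % for the south run. From 40.0 % at 260 h, that figure asks for a decade time of 316 h, against the 1020 h I read. In the north-east run, half the charge had turned into product at 112 h. The decade time carried that run to 35.8 % at 260 h, and the reading was 35.5 %.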